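**Retrosynthetic overview**

1. The last disconnections are the five O–benzyl bonds (hydrogenolysis) and then the two aryl ester C(=O)–O bonds at O1 and O4 of the central ring. These lead back to the symmetrical hydroquinone 8 and its quinone 9; the 3-phenylpropanoyl group goes on first and the (S)-3-(benzyloxy)butanoyl group second.
2. Feature: in the central ring (numbered as in the target SMILES) the hydroxyl carbons C2 and C5 are para to each other, and each sits between an aryl carbon (C3, C6) and an ester carbon (C1, C4). They are therefore the two CH positions of a 2,5-diaryl-1,4-benzoquinone whose carbonyl carbons are C1 and C4.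
3. Key disconnection: the C2–O and C5–O bonds, made by adding benzyl alcohol twice to quinone 4 with reoxidation after each addition. This leaves O2 and O5 as benzyl ethers, so that after reduction only O1 and O4 are free for acylation.
4. Quinone 4 comes from a double Suzuki coupling of 1,4-dibromo-2,5-dimethoxybenzene with 4-(benzyloxy)phenylboronic acid, followed by oxidative demethylation.
5. No ring is formed in the route: the central ring comes from 1, the two outer rings from 2, and the stereocentre from ethyl (S)-3-hydroxybutanoate.

Key step: step 3

Remark on the chemistry: it is assumed that the aryl esters of the hexasubstituted central ring do not migrate to a neighbouring free hydroxyl under neutral conditions, since the target is itself an isolable compound of this kind; commercial 12 is taken as enantiopure.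

**Route**

Step 1
Reactants: 1 1,4-dibromo-2,5-dimethoxybenzene; 2 4-(benzyloxy)phenylboronic acid (two molecules)
Product: 3 2,5-bis(4-(benzyloxy)phenyl)-1,4-dimethoxybenzene
Conditions: Pd(PPh3)4 (5 mol %), K2CO3, toluene/EtOH/H2O, 90 °C, Ar
Reagents that add atoms: none
Why: Double Suzuki–Miyaura coupling, in which both aryl bromides of 1 add oxidatively to zerovalent palladium and couple with the boronic acid while the methyl and benzyl ethers are inert.

Step 2
Reactants: 3 2,5-bis(4-(benzyloxy)phenyl)-1,4-dimethoxybenzene
Product: 4 2,5-bis(4-(benzyloxy)phenyl)-1,4-benzoquinone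
Conditions: (NH4)2Ce(NO3)6 (3 equiv), MeCN/CH2Cl2/H2O, 0 °C to rt
Reagents that add atoms: water, O
Why: Oxidative demethylation of a 1,4-dimethoxyarene by tetravalent cerium, in which the doubly alkoxylated central ring is the most easily oxidised, water attacks its radical cation at the two methoxy-bearing carbons and methanol is lost, while the mono-alkoxy outer rings and their unsubstituted benzyl ethers should survive.

Step 3
Reactants: 4 2,5-bis(4-(benzyloxy)phenyl)-1,4-benzoquinone; 5 benzyl alcohol (two molecules)
Product: 9 2,5-bis(benzyloxy)-3,6-bis(4-(benzyloxy)phenyl)-1,4-benzoquinone, via monobenzyloxy hydroquinone 6 (not isolated), via monobenzyloxy quinone 7 (not isolated), via bis(benzyloxy) hydroquinone 8 (not isolated)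
Conditions: BnOH (15 equiv), ZnCl2 (anhydrous, 2 equiv), chloranil (2.2 equiv), 4 Å MS, PhCl, 70 °C, Ar
Reagents that add atoms: none
Why: Proposed new method: ZnCl2 binds the C4 carbonyl of 4 and benzyl alcohol adds in a conjugate sense to the unsubstituted C2 (beta to C4=O, the developing zinc enolate being stabilised by the C3 aryl group), tautomerisation gives hydroquinone 6, and chloranil, which has no CH position of its own, dehydrogenates 6 to quinone 7; in 7 the new ether oxygen on C2 donates only into the C4 carbonyl, so the C1 carbonyl still activates the last CH (C5, beta to C1=O) for the second addition, and dehydrogenation of the resulting hydroquinone 8 gives 9. The closest known reaction is the ZnCl2-promoted addition of alcohols to 1,4-benzoquinone and alkylquinones with reoxidation in the flask (benzoquinone to 2,5-dimethoxybenzoquinone); it has not been shown at a quinone CH flanked by an aryl group or with benzyl alcohol as the nucleophile. No ring is closed and no stereocentre is formed. The step needs conjugate addition to prevail over carbonyl addition, which is secured because hemiketal formation is reversible whereas the conjugate adduct aromatises irreversibly, and it needs site selectivity, which is fixed because C2 and C5 are the only unsubstituted carbons of the quinone ring. Chloranil is chosen as terminal oxidant because it is a stronger acceptor than 7 and 9 yet should not oxidise benzyl alcohol or benzyl ethers at this temperature, and because ZnCl2 would be destroyed by a silver oxide oxidant.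

Step 4
Reactants: 9 2,5-bis(benzyloxy)-3,6-bis(4-(benzyloxy)phenyl)-1,4-benzoquinone
Product: 8 2,5-bis(benzyloxy)-3,6-bis(4-(benzyloxy)phenyl)benzene-1,4-diol
Conditions: Na2S2O4 (aq), THF, rt, Ar; used at once
Reagents that add atoms: none
Why: Two-electron reduction of a quinone to its hydroquinone by dithionite, which leaves benzyl ethers untouched and gives, now as an isolated compound, the same diol that step 3 passes through, with only O1 and O4 free.

Step 5
Reactants: 8 2,5-bis(benzyloxy)-3,6-bis(4-(benzyloxy)phenyl)benzene-1,4-diol; 10 3-phenylpropanoyl chloride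
Product: 11 2,5-bis(benzyloxy)-4-hydroxy-3,6-bis(4-(benzyloxy)phenyl)phenyl 3-phenylpropanoate
Conditions: 10 (0.9 equiv), pyridine, DMAP (cat.), CH2Cl2, −20 to 0 °C, Ar
Reagents that add atoms: none
Why: Acylation of a phenol by an acid chloride under nucleophilic catalysis, in which the two hydroxyls of centrosymmetric 8 are equivalent, the first ester lowers the nucleophilicity of the para hydroxyl, and a deficit of 10 should make the monoester the main product, with unreacted 8 recovered as quinone 9 after exposure to air and returned to step 4.

Step 6
Reactants: 12 ethyl (S)-3-hydroxybutanoate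
Product: 13 ethyl (S)-3-(benzyloxy)butanoate
Conditions: benzyl 2,2,2-trichloroacetimidate (1.5 equiv), TfOH (cat.), cyclohexane/CH2Cl2, 0 °C to rt
Reagents that add atoms: benzyl 2,2,2-trichloroacetimidate, N=C(OCc1ccccc1)C(Cl)(Cl)Cl
Why: Acid-catalysed O-benzylation with a trichloroacetimidate, which avoids the retro-aldol and beta-elimination pathways that a beta-hydroxy ester suffers under basic benzylation and leaves the C3 stereocentre untouched because only the O–H bond is replaced.

Step 7
Reactants: 13 ethyl (S)-3-(benzyloxy)butanoate
Product: 14 (S)-3-(benzyloxy)butanoic acid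
Conditions: LiOH, THF/H2O, 0 °C to rt; then 1 M HCl
Reagents that add atoms: lithium hydroxide, [Li+].[OH-]
Why: Ester saponification by acyl–oxygen cleavage at low temperature, under which the beta-benzyloxy group should not be eliminated and the stereocentre, which is not alpha to the carbonyl, cannot epimerise.

Step 8
Reactants: 11 2,5-bis(benzyloxy)-4-hydroxy-3,6-bis(4-(benzyloxy)phenyl)phenyl 3-phenylpropanoate; 14 (S)-3-(benzyloxy)butanoic acid
Product: 15 2,5-bis(benzyloxy)-3,6-bis(4-(benzyloxy)phenyl)-4-((3-phenylpropanoyl)oxy)phenyl (S)-3-(benzyloxy)butanoate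
Conditions: 14 (1.5 equiv), DIC (N,N'-diisopropylcarbodiimide), DMAP, CH2Cl2, 0 °C to rt, Ar
Reagents that add atoms: none
Why: Steglich esterification, in which DMAP passes the O-acylisourea of 14 on as an acylpyridinium ion that acylates the remaining hindered phenol, the neighbouring oxygens being locked as benzyl ethers so that no ester can migrate and the (S) centre, beta to the carbonyl, being carried over unchanged.

Step 9
Reactants: 15 2,5-bis(benzyloxy)-3,6-bis(4-(benzyloxy)phenyl)-4-((3-phenylpropanoyl)oxy)phenyl (S)-3-(benzyloxy)butanoate
Product: 16 2,5-dihydroxy-3,6-bis(4-hydroxyphenyl)-4-((3-phenylpropanoyl)oxy)phenyl (S)-3-hydroxybutanoate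
Conditions: H2 (1 atm), 10% Pd/C, EtOAc/THF, rt; filtration and evaporation under Ar
Reagents that add atoms: none
Why: Hydrogenolysis of benzyl ethers over Pd/C in a neutral medium should remove all five benzyl groups (two on the central ring, two on the outer rings, one on the side-chain alcohol) as toluene while the aryl esters and the stereocentre are inert, and the neutral, air-free work-up guards against ester migration to the freed neighbouring hydroxyls and against oxidation of the hydroquinone.

**Compound list**

1 | 1,4-dibromo-2,5-dimethoxybenzene | COc1cc(Br)c(OC)cc1Br | starting material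
2 | 4-(benzyloxy)phenylboronic acid | OB(O)c1ccc(OCc2ccccc2)cc1 | starting material
3 | 2,5-bis(4-(benzyloxy)phenyl)-1,4-dimethoxybenzene | COc1cc(-c2ccc(OCc3ccccc3)cc2)c(OC)cc1-c1ccc(OCc2ccccc2)cc1 | intermediate
4 | 2,5-bis(4-(benzyloxy)phenyl)-1,4-benzoquinone | O=C1C=C(c2ccc(OCc3ccccc3)cc2)C(=O)C=C1c1ccc(OCc2ccccc2)cc1 | intermediate
5 | benzyl alcohol | OCc1ccccc1 | starting material
6 | 3-(benzyloxy)-2,5-bis(4-(benzyloxy)phenyl)benzene-1,4-diol | Oc1cc(-c2ccc(OCc3ccccc3)cc2)c(O)c(OCc2ccccc2)c1-c1ccc(OCc2ccccc2)cc1 | intermediate
7 | 3-(benzyloxy)-2,5-bis(4-(benzyloxy)phenyl)-1,4-benzoquinone | O=C1C=C(c2ccc(OCc3ccccc3)cc2)C(=O)C(OCc2ccccc2)=C1c1ccc(OCc2ccccc2)cc1 | intermediate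
8 | 2,5-bis(benzyloxy)-3,6-bis(4-(benzyloxy)phenyl)benzene-1,4-diol | Oc1c(OCc2ccccc2)c(-c2ccc(OCc3ccccc3)cc2)c(O)c(OCc2ccccc2)c1-c1ccc(OCc2ccccc2)cc1 | intermediate
9 | 2,5-bis(benzyloxy)-3,6-bis(4-(benzyloxy)phenyl)-1,4-benzoquinone | O=C1C(OCc2ccccc2)=C(c2ccc(OCc3ccccc3)cc2)C(=O)C(OCc2ccccc2)=C1c1ccc(OCc2ccccc2)cc1 | intermediate
10 | 3-phenylpropanoyl chloride | O=C(Cl)CCc1ccccc1 | starting material
11 | 2,5-bis(benzyloxy)-4-hydroxy-3,6-bis(4-(benzyloxy)phenyl)phenyl 3-phenylpropanoate | O=C(CCc1ccccc1)Oc1c(OCc2ccccc2)c(-c2ccc(OCc3ccccc3)cc2)c(O)c(OCc2ccccc2)c1-c1ccc(OCc2ccccc2)cc1 | intermediate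
12 | ethyl (S)-3-hydroxybutanoate | C[C@H](O)CC(=O)OCC | starting material
13 | ethyl (S)-3-(benzyloxy)butanoate | C[C@H](OCc1ccccc1)CC(=O)OCC | intermediate
14 | (S)-3-(benzyloxy)butanoic acid | C[C@H](OCc1ccccc1)CC(=O)O | intermediate
15 | 2,5-bis(benzyloxy)-3,6-bis(4-(benzyloxy)phenyl)-4-((3-phenylpropanoyl)oxy)phenyl (S)-3-(benzyloxy)butanoate | C[C@H](OCc1ccccc1)CC(=O)Oc1c(OCc2ccccc2)c(-c2ccc(OCc3ccccc3)cc2)c(OC(=O)CCc2ccccc2)c(OCc2ccccc2)c1-c1ccc(OCc2ccccc2)cc1 | intermediate
16 | 2,5-dihydroxy-3,6-bis(4-hydroxyphenyl)-4-((3-phenylpropanoyl)oxy)phenyl (S)-3-hydroxybutanoate | C[C@H](O)CC(=O)Oc1c(O)c(-c2ccc(O)cc2)c(OC(=O)CCc2ccccc2)c(O)c1-c1ccc(O)cc1 | target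

**Step count and risks**

Total step count: 9. Longest linear sequence: 7 steps (steps 1, 2, 3, 4, 5, 8, 9); steps 6 and 7 form a two-step side branch that joins at step 8.

Steps most likely to fail:

Step 3. The conjugate addition of benzyl alcohol at a quinone carbon flanked by an aryl group may be too slow. The route may also stall after the first addition because the mono-ether quinone is a poorer acceptor, so that Lewis-acid-promoted self-condensation of benzyl alcohol or substitution of chloride on the oxidant consumes the reagents instead. The fallback uses known chemistry and sets out from 4. Bromination with Br2 in AcOH/CHCl3 (addition to each quinone double bond and loss of HBr) should give 2,5-dibromo-3,6-bis(4-(benzyloxy)phenyl)-1,4-benzoquinone F1. Treatment of F1 with sodium benzyloxide (from 5 and NaH) in THF at 0 °C then replaces both vinylic bromides by addition–elimination, with no redox step, and the route is rejoined at 9. This is the classical way of oxygenating 2,5-diarylquinones.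

Step 9. Hydrogenolysis may stop short at the two flanked benzyl ethers of the central ring or at the secondary alkyl benzyl ether. On long exposure an ester may migrate to the neighbouring freed hydroxyl, or the product hydroquinone may be oxidised by air during work-up. The fallback sets out from 15 and replaces reduction by Lewis-acid debenzylation: BCl3 with pentamethylbenzene as cation scavenger in CH2Cl2 at −78 to 0 °C, quenched with MeOH. The benzyl groups are transferred to the scavenger while the aryl esters stay intact, and the route is rejoined at 16 (no new compound, F0).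

Step 5. Mono-selectivity may be poor, with over-acylation to the diester, and the electron-rich diol may be reoxidised by air before it is acylated. The fallback sets out from quinone 9 and avoids the free diol altogether: an N-heterocyclic-carbene-catalysed redox acylation with 3-phenylpropanal (3-ethylbenzothiazolium bromide, Et3N, THF, rt). The Breslow intermediate reduces the quinone and the acyl azolium ion so formed acylates one oxygen of the hydroquinone, so that each quinone can take up only one ester. This reaction type is known for 1,4-naphthoquinones and aldehydes, and the route is rejoined at 11 (no new compound, F0).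

**Further compounds**

F1 | step 3 | 2,5-dibromo-3,6-bis(4-(benzyloxy)phenyl)-1,4-benzoquinone | O=C1C(Br)=C(c2ccc(OCc3ccccc3)cc2)C(=O)C(Br)=C1c1ccc(OCc2ccccc2)cc1
F0 | step 9 | none | none
F0 | step 5 | none | none
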